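**Plan**

Numbering: C6 is the spiro carbon. Ring B is C6–C1H2–C2HBr–C3(Cl)(CH3)–C4H2–C5H2. Ring A is C6–C7(=C14H2)–C8H2–C9H(OH)–C10HBr–C11(CH3)2.
Cuts, in retrosynthetic order: C9–H; C8–H (methylidene unmasked from a C14 allylsilane); C10–Br; C7–C14; C3–Cl together with C4–H; C2–C3 together with C3–C4; last C6–C1 and C6–C5.
Enabling feature: the methyl-bearing C3 lies between C2 and C4. Ring B is therefore the Cs-symmetric cyclopentene C6–C1–C2=C4–C5 plus one CH3–C–Br unit, whose bromine moves to C2 when the C2–C4 bond opens.
Forward order: ring A comes with dimedone. The cyclopentene is spiro-annulated at C6, enlarged to ring B and hydrochlorinated. Ring A is then finished (C14, C10–Br, methylidene, C9–OH).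
Stereochemistry: C2 and C6 come from carbene attack on the C7 face, same-face bromide return and a chiral bromide-binding catalyst that selects C2 over C4. C3 comes from anti opening of the C2/C3 bromonium ion. C9 comes from an oxazaborolidine catalyst. C10 forms without bias, and the same catalyst selects its (R) epimer.

Key step: step 4

Assumption: the sense of induction of the thiourea in step 4 cannot be predicted, so the catalyst antipode that leads to the (6S,10S)-allylic bromide is meant; both antipodes derive from commercial tert-leucine.

**Route**

Step 1
Reactants: 1 dimedone (5,5-dimethylcyclohexane-1,3-dione); 2 2-methylpropan-1-ol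
Product: 3 3-(2-methylpropoxy)-5,5-dimethylcyclohex-2-en-1-one
Conditions: TsOH·H2O (cat), PhMe, reflux, Dean–Stark
Reagents that add atoms: none
Why: Acid-catalysed vinylogous ester formation from a cyclic 1,3-diketone is driven to completion by azeotropic removal of water, and the symmetry of 1 allows only one product.

Step 2
Reactants: 3 vinylogous ester; 4 cis-1,4-dichlorobut-2-ene
Product: 5 racemic 6-[(2Z)-4-chlorobut-2-en-1-yl]-3-(2-methylpropoxy)-5,5-dimethylcyclohex-2-en-1-one
Conditions: LDA, THF, −78 °C; 4 (3 equiv), DMPU, −78 °C → rt
Reagents that add atoms: none
Why: Kinetic deprotonation of a 3-alkoxyenone occurs at the α′ carbon C6 and the lithium enolate displaces one allylic chloride (Stork–Danheiser α′-alkylation), the excess of 4 suppressing bridging of two enolates, while the C6 stereocentre forms racemic and is erased in step 3.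

Step 3
Reactants: 5 allylic chloride
Product: 6 8-(2-methylpropoxy)-10,10-dimethylspiro[4.5]deca-2,7-dien-6-one (achiral)
Conditions: KHMDS, THF, −78 °C → rt
Reagents that add atoms: none
Why: Intramolecular enolate alkylation (5-exo-tet): under equilibrating conditions only the C6 enolate has the chloride within reach because the Z alkene folds CH2Cl back onto C6, C-alkylation to a five-membered ring beats O-alkylation to a seven-membered ring, and the product is achiral because C1 and C5 are equivalent.

Step 4
Reactants: 6 spiro[4.5]decadienone vinylogous ester; 7 1,1-dibromoethane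
Product: 10 (6S,10S)-10-bromo-5,5,9-trimethyl-3-(2-methylpropoxy)spiro[5.5]undeca-2,8-dien-1-one (allylic bromide; Br on C2 syn to C7), via 1,1-dibromoethyllithium 8 (not isolated), via endo-bromocyclopropane 9 (not isolated)
Conditions: 7 (excess), LiTMP (slight deficit to 7), THF–Et2O–pentane, −105 °C; then 6, −105 → −60 °C (repeated charges); filtration through SiO2 at −60 °C (Et2O); chiral N-[3,5-bis(trifluoromethyl)phenyl]thiourea of tert-leucine 2-arylpyrrolidine amide (10 mol %), PhMe, 4 Å MS, −60 → −30 °C; used at once
Reagents that add atoms: none
Why: Proposed new method: pre-formed 8 loses LiBr and transfers bromo(methyl)carbene in a concerted [2+1] addition to the only unpolarised alkene C2=C4, making C2–C3 and C3–C4; the closest known reaction types are halocarbene addition to cyclopentenes followed by thermal cyclopropyl-to-allyl halide ring expansion, and hydrogen-bond-donor (anion-binding) catalysis of SN1-type ion pairs, whose combination for an enantioselective bromide return is untested. In 9 the endo C3–Br bond ionises in concert with disrotatory two-electron electrocyclic opening of C2–C4, the only mode that places a cis-allyl cation inside a ring, so the three-membered ring closes by cheletropic addition and six-membered ring B arises by enlargement of the bicyclo[3.1.0]hexane rather than by an end-to-end cyclisation. The relative configuration of C2 and C6 rests on the substrate: the carbene should approach the cyclopentene face flanked by the flat C7 carbonyl and avoid the face under the C11 methyl groups, and because bromide leaves and returns on that same face it ends up syn to C7. The choice between the enantiotopic termini C2 and C4, which fixes C2 and C6 in the absolute sense, is left to the thiourea, which binds the departing bromide, lowers the ionisation barrier below that of the background reaction, holds the Cs-symmetric cation by a cation–π contact and a hydrogen bond to the C7 carbonyl, and releases bromide to one terminus. Chemoselectivity is secured by the push–pull deactivation of C8=C9, by the absence of free amide base (C10–H is the only acidic site of 6), by removal of LiBr and amine before the catalyst is added, and by the inertness of the exo-bromo isomer, which is separated afterwards. The product is kept cold because re-ionisation would racemise it through a degenerate 1,3-bromide shift.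

Step 5
Reactants: 10 allylic bromide
Product: 11 (6S,8S,9S)-8-bromo-9-chloro-5,5,9-trimethyl-3-(2-methylpropoxy)spiro[5.5]undec-2-en-1-one (Cl on C3 anti to Br on C2)
Conditions: HCl (g), CH2Cl2, −40 → 0 °C, anhydrous; cold aq NaHCO3
Reagents that add atoms: hydrogen chloride Cl
Why: Ionic Markovnikov hydrochlorination with neighbouring-group participation, the reaction type by which HX adds to 3-halocyclohexenes to give trans-1,2-dihalides: the proton goes to C4, the developing tertiary C3 cation is bridged from the C7 face by the pseudo-axial C2 bromine, and chloride opens the unsymmetrical bromonium ion at C3 from the opposite face, which sets C3 with Cl anti to Br, while anhydrous cold conditions leave the vinylogous ester only reversibly protonated.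

Step 6
Reactants: 11 bromochloride vinylogous ester
Product: 13 (6S,8S,9S)-8-bromo-9-chloro-5,5,9-trimethyl-1-[(trimethylsilyl)methyl]spiro[5.5]undec-1-en-3-one (C9 enone; CH2SiMe3 on C7), via tertiary carbinol 12 (not isolated)
Conditions: Me3SiCH2Li, CeCl3, THF, −78 → 0 °C; then 1 M HCl, THF, 0 °C, short contact
Reagents that add atoms: (trimethylsilyl)methyllithium [Li]C[Si](C)(C)C; water O
Why: Stork–Danheiser carbonyl transposition: the oxophilic and weakly basic organocerium reagent adds 1,2 to the hindered C7 carbonyl without displacing or eliminating the alkyl halides, and brief dilute acid ionises carbinol 12 to a cation whose charge rests mainly on the isobutoxy oxygen, so that water enters at C9 and isobutanol leaves faster than silicon is lost, the transient C7 stereocentre disappearing in the process.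

Step 7
Reactants: 13 silylmethyl enone
Product: 15 (4R,6R,8S,9S)-4,8-dibromo-9-chloro-5,5,9-trimethyl-1-[(trimethylsilyl)methyl]spiro[5.5]undec-1-en-3-one (C10 bromide on the ring A face that carries C1), via silyl dienol ether 14 (not isolated)
Conditions: LDA, Me3SiCl, THF, −78 °C; crude 14, NBS (1.0 equiv), THF, −78 °C
Reagents that add atoms: N-bromosuccinimide O=C1CCC(=O)N1Br; chlorotrimethylsilane C[Si](C)(C)Cl (silicon stays only in 14)
Why: Kinetic α′-enolisation at C10 (the site reached by the carbonyl-bound lithium amide, as in isophorone), O-silylation and electrophilic bromination of the cross-conjugated silyl dienol ether, which is far more nucleophilic than the carbonyl-conjugated allylsilane; little facial bias can be counted on at C10 because the two faces of ring A differ only through the remote C2/C4 substituents, so the (10R) epimer named here is carried on together with its epimer and the sorting is left to step 9.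

Step 8
Reactants: 15 α′-bromo silylmethyl enone
Product: 16 (2R,6R,8S,9S)-2,8-dibromo-9-chloro-1,1,9-trimethyl-5-methylidenespiro[5.5]undecan-3-one
Conditions: Bu4NF, AcOH, THF, −78 → −20 °C; neutral work-up, used directly
Reagents that add atoms: none
Why: Fluoride-induced protodesilylation of a vinylogous α-silyl ketone: attack on silicon frees the C9/C8/C7/C14 dienolate without any strong base, acetic acid protonates it kinetically at the α-carbon C8, which leaves the C7=C14 methylidene out of conjugation, and the buffered cold medium spares the C10 bromide, the bromochloride and the C10 configuration.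

Step 9
Reactants: 16 β,γ-unsaturated α′-bromoketone
Product: 17 (2R,3S,6R,8S,9S)-2,8-dibromo-9-chloro-1,1,9-trimethyl-5-methylidenespiro[5.5]undecan-3-ol (target)
Conditions: (R)-2-methyl-CBS-oxazaborolidine, catecholborane (limiting), PhMe, −78 °C; MeOH, aq NaHCO3; chromatography
Reagents that add atoms: none
Why: Corey–Bakshi–Shibata reduction: taking C10 (CHBr next to CMe2) as the large flank and C8H2 as the small one, the (R)-catalyst delivers hydride to the face that gives (9S), which for the (10R)-ketone coincides with the substrate-preferred equatorial attack (the axial C11 methyl blocks the axial path) and gives the cis-bromohydrin, whereas the (10S)-epimer is mismatched, reacts more slowly and is removed as ketone or as the readily separable trans-bromohydrin, catecholborane at −78 °C leaving the methylidene untouched.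

**Compound list**

1 | dimedone | CC1(C)CC(=O)CC(=O)C1 | starting material
2 | 2-methylpropan-1-ol | CC(C)CO | starting material
3 | 3-(2-methylpropoxy)-5,5-dimethylcyclohex-2-en-1-one | CC(C)COC1=CC(=O)CC(C)(C)C1 | intermediate
4 | cis-1,4-dichlorobut-2-ene | ClC/C=C\CCl | starting material
5 | racemic 6-[(2Z)-4-chlorobut-2-en-1-yl]-3-(2-methylpropoxy)-5,5-dimethylcyclohex-2-en-1-one | O=C1C=C(OCC(C)C)CC(C)(C)C1C/C=C\CCl | intermediate
6 | 8-(2-methylpropoxy)-10,10-dimethylspiro[4.5]deca-2,7-dien-6-one | O=C1C=C(OCC(C)C)CC(C)(C)C12CC=CC2 | intermediate
7 | 1,1-dibromoethane | CC(Br)Br | starting material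
8 | 1,1-dibromoethyllithium (carbenoid, not isolated) | CC(Br)(Br)[Li] | intermediate
9 | endo-bromo, exo-methyl cyclopropane on the C7 face of 6 (6-bromo-6-methylbicyclo[3.1.0]hexane spiro-linked at its C3 to ring A; Cs, not isolated) | O=C1C=C(OCC(C)C)CC(C)(C)[C@@]12C[C@@H]3[C@H](C2)[C@]3(C)Br | intermediate
10 | (6S,10S)-10-bromo-5,5,9-trimethyl-3-(2-methylpropoxy)spiro[5.5]undeca-2,8-dien-1-one | O=C1C=C(OCC(C)C)CC(C)(C)[C@@]12CC=C(C)[C@@H](Br)C2 | intermediate
11 | (6S,8S,9S)-8-bromo-9-chloro-5,5,9-trimethyl-3-(2-methylpropoxy)spiro[5.5]undec-2-en-1-one | O=C1C=C(OCC(C)C)CC(C)(C)[C@@]12CC[C@](C)(Cl)[C@@H](Br)C2 | intermediate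
12 | C7 tertiary carbinol from addition of Me3SiCH2 to 11 (C7 configuration undefined, not isolated) | C[Si](C)(C)CC1(O)C=C(OCC(C)C)CC(C)(C)[C@@]12CC[C@](C)(Cl)[C@@H](Br)C2 | intermediate
13 | (6S,8S,9S)-8-bromo-9-chloro-5,5,9-trimethyl-1-[(trimethylsilyl)methyl]spiro[5.5]undec-1-en-3-one | C[Si](C)(C)CC1=CC(=O)CC(C)(C)[C@@]12CC[C@](C)(Cl)[C@@H](Br)C2 | intermediate
14 | cross-conjugated trimethylsilyl dienol ether of 13 (C9–OSiMe3, C9=C10, C7=C8; not isolated) | C[Si](C)(C)CC1=CC(O[Si](C)(C)C)=CC(C)(C)[C@@]12CC[C@](C)(Cl)[C@@H](Br)C2 | intermediate
15 | (4R,6R,8S,9S)-4,8-dibromo-9-chloro-5,5,9-trimethyl-1-[(trimethylsilyl)methyl]spiro[5.5]undec-1-en-3-one | C[Si](C)(C)CC1=CC(=O)[C@H](Br)C(C)(C)[C@@]12CC[C@](C)(Cl)[C@@H](Br)C2 | intermediate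
16 | (2R,6R,8S,9S)-2,8-dibromo-9-chloro-1,1,9-trimethyl-5-methylidenespiro[5.5]undecan-3-one | C=C1CC(=O)[C@H](Br)C(C)(C)[C@@]12CC[C@](C)(Cl)[C@@H](Br)C2 | intermediate
17 | (2R,3S,6R,8S,9S)-2,8-dibromo-9-chloro-1,1,9-trimethyl-5-methylidenespiro[5.5]undecan-3-ol | C=C1C[C@H](O)[C@H](Br)C(C)(C)[C@@]12CC[C@](C)(Cl)[C@@H](Br)C2 | target

Total step count: 9. Longest linear sequence: 9 steps (1 → 17).

**Steps most likely to fail**

**Step 4.**
- The carbenoid may rearrange to vinyl bromide by a 1,2-hydride shift faster than it cyclopropanates, or it may act as a base toward C10–H.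
- Compound 9 may open without the catalyst during the cold filtration.
- The catalyst may discriminate poorly between C2 and C4.
- The product may racemise by re-ionisation, or the cation may be captured by the C7 carbonyl oxygen.

Fallback (known chemistry only): absolute control is handed to a covalently bound auxiliary and to separation of diastereomers. Setting out from 6, acid-catalysed alkoxy exchange with (−)-menthol (TsOH, PhMe, removal of isobutanol) gives menthyl vinylogous ester F1. Carbenoid 8 is added as in step 4 and the mixture is simply warmed to room temperature. Endo-bromocyclopropane F2 then opens thermally to two allylic bromides that are now diastereomers, the (6S,10S) allylic bromide F3 and the (6R,10R) allylic bromide F4. They are separated by crystallisation or chromatography. F4 is returned to the mixture by gentle warming in toluene, where the suprafacial 1,3-bromide shift through the contact ion pair interconverts the two. F3 is hydrochlorinated as in step 5 to menthyl bromochloride F5. Me3SiCH2CeCl2 followed by dilute acid, through menthyl carbinol F6, expels menthol and rejoins the route at 13.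

**Step 5.**
- Hydrogen chloride may assist ionisation of the allylic C2–Br bond before the alkene is protonated. This would cause halide exchange and loss of enantiopurity through the symmetrical cation.
- Protonation may be slow because of the inductive effect of bromine.
- Prolonged contact may cleave the vinylogous ester.

Fallback: the same bridged ion is reached from the other side, by adding Br+ and Cl− to the transposed alkene. Setting out from 10, an NHC–copper hydride catalysed SN2′ reduction (hydrosilane, LiOt-Bu, THF) delivers hydride to C4 and expels the C2 bromide. No symmetrical allyl species is involved, so the C6 configuration is kept in trisubstituted alkene F7. Me3SiCH2CeCl2 and dilute acid, through carbinol F8, give silylmethyl enone F9, in which ring A no longer carries an electron-rich double bond. Anti bromochlorination with BrCl made in situ (NBS, BnEt3NCl, CH2Cl2, −78 °C) then attacks only C2=C3. The productive bromonium ion lies on the C7 face, because a diaxial opening on the other face would set bromine against the quaternary C11. Chloride enters at the tertiary C3, and the route is rejoined at 13.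

**Step 8.**
- The dienolate may be protonated at C14, which returns the double bond to conjugation.
- It may expel the C10 bromide in a Favorskii-type process.
- C10 may epimerise.

Fallback: the order of reduction and desilylation is reversed, so that no enolate is formed. Setting out from 15, the ketone is reduced first with the (R)-oxazaborolidine and catecholborane to allylic alcohol F10. The bulky C10 flank again acts as the large group, and the same sorting of C10 epimers applies. The methylidene is then made by SE2′ protodesilylation of the now electron-rich allylsilane (BF3·2AcOH, CH2Cl2, −20 °C). The proton adds at C8 and silicon leaves from C14, while the electron-withdrawing C10 bromide slows competing ionisation at C9. This leads directly to 17.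

**Further compounds**

F1 | step 4 | menthyl vinylogous ester of the spiro[4.5]decadienone | O=C1C=C(O[C@@H]3C[C@H](C)CC[C@H]3C(C)C)CC(C)(C)C12CC=CC2
F2 | step 4 | endo-bromocyclopropane, menthyl series | O=C1C=C(O[C@@H]3C[C@H](C)CC[C@H]3C(C)C)CC(C)(C)[C@@]12C[C@@H]3[C@H](C2)[C@]3(C)Br
F3 | step 4 | (6S,10S) allylic bromide, menthyl series | O=C1C=C(O[C@@H]3C[C@H](C)CC[C@H]3C(C)C)CC(C)(C)[C@@]12CC=C(C)[C@@H](Br)C2
F4 | step 4 | (6R,10R) allylic bromide, menthyl series | O=C1C=C(O[C@@H]3C[C@H](C)CC[C@H]3C(C)C)CC(C)(C)[C@]12CC=C(C)[C@H](Br)C2
F5 | step 4 | menthyl bromochloride | O=C1C=C(O[C@@H]3C[C@H](C)CC[C@H]3C(C)C)CC(C)(C)[C@@]12CC[C@](C)(Cl)[C@@H](Br)C2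
F6 | step 4 | menthyl carbinol (C7 configuration undefined) | C[Si](C)(C)CC1(O)C=C(O[C@@H]3C[C@H](C)CC[C@H]3C(C)C)CC(C)(C)[C@@]12CC[C@](C)(Cl)[C@@H](Br)C2
F7 | step 5 | trisubstituted alkene (C2=C3) vinylogous ester | O=C1C=C(OCC(C)C)CC(C)(C)[C@@]12CCC(C)=CC2
F8 | step 5 | carbinol from F7 (C7 configuration undefined) | C[Si](C)(C)CC1(O)C=C(OCC(C)C)CC(C)(C)[C@@]12CCC(C)=CC2
F9 | step 5 | silylmethyl enone with C2=C3 alkene | C[Si](C)(C)CC1=CC(=O)CC(C)(C)[C@@]12CCC(C)=CC2
F10 | step 8 | (9S,10R) allylic alcohol bearing the C14 allylsilane | C[Si](C)(C)CC1=C[C@H](O)[C@H](Br)C(C)(C)[C@@]12CC[C@](C)(Cl)[C@@H](Br)C2
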